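The left-handed product of the eta run stands at 49.7 % after 0.625 d and at 49.9 % after 8.00 d, which is what the left-handed substrate can give, half of the two substrates together, so that substrate is the limiting reagent for this product. The new flask differs from eta in holding half of its catalyst, and with the same left-handed charge it can be expected to end at the same ceiling; what remains open is how fast it passes the conversion asked about.

| flask | left-handed substrate | right-handed substrate | coupling partner | free catalyst | remark |
|---|---|---|---|---|---|
| theta | 20 mM | 20 mM | 27 mM | 0.20 mM | run made earlier |
| epsilon | 20 mM | 20 mM | 60 mM | 0.20 mM | run made earlier |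
| eta | 20 mM | 20 mM | 40 mM | 0.40 mM | run made earlier |
| flask | 20 mM | 20 mM | 40.0 mM | 0.20 mM |  |

- theta (time / d: left-handed product / %): 0.625: 43.8; 1.04: 46.7; 1.67: 48.2; 2.50: 48.4; 3.00: 47.9; 5.00: 48.9; 8.00: 50.5
- epsilon (time / d: left-handed product / %): 1.25: 48.7; 2.50: 49.3; 3.00: 48.9; 5.00: 50.3; 6.00: 50.9; 8.00: 50.4
- eta (time / d: left-handed product / %): 0.625: 49.7; 2.08: 50.3; 4.00: 50.2; 6.00: 50.1; 8.00: 49.9

(scatter of a reading: 0.5 percentage points)

- free catalyst is single-handed; left-handed substrate and right-handed substrate are mirror images of each other, charged as a racemate, each of them at the stated concentration
- the earlier runs were read with a standard deviation of 0.5 percentage points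

* apparent order in free catalyst when 30 % of the left-handed substrate and right-handed substrate together are converted (percent change of the rate of making left-handed product for one percent more free catalyst charged)
* factor on the rate of making left-handed product when 30 % of the left-handed substrate and right-handed substrate together are converted if free catalyst is charged twice over

Theta shows the speed falling. Reckoned on the left-handed substrate remaining, its first-order constant is 3.34 d⁻¹ up to the first reading but 1.52 d⁻¹ between the first and the second, so, as a reading with the scatter of 0.5 points on small remainders, it decays at 1.51 d⁻¹. My assumption, which sets aside the coupling partner that theta spends as it makes product, is that this decay runs on the clock, whatever the catalyst charged. Scaling theta's early constant by the coupling partner gives the flask 4.95 d⁻¹, and so 0.185 d to reach 30 %. The clock number, the decay constant times the time to reach the conversion asked about, is then 0.280. More catalyst shortens that time and so spares the rate some decay, which makes the order one plus the clock number, 1.28, and the factor on doubling 2.30.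

The forecast, grounded in “catalyst loss per turnover”, gives an order of 2.3 and a factor of 3.3, both above this reckoning. The simulation gives an order of 1.3 and a factor of 2.37.

    2 coupling partner → homo dimer (k = 1.40 M⁻¹ h⁻¹)
    coupling partner + catalyst intermediate A → free catalyst + left-handed product (k = 1600 M⁻¹ h⁻¹)
    free catalyst + right-handed substrate ⇌ catalyst intermediate B (K = 29.0 M⁻¹, k = 54000 M⁻¹ h⁻¹)
    free catalyst ⇌ dormant form (K = 1.90, k = 0.210 h⁻¹)
    free catalyst + left-handed substrate ⇌ catalyst intermediate A (K = 240 M⁻¹, k = 16000 M⁻¹ h⁻¹)
    coupling partner + catalyst intermediate B → free catalyst + right-handed product (k = 220 M⁻¹ h⁻¹)

The flask passes 30 % after 0.0977 d, about half the reckoned 0.185 d, while the forward step from free catalyst into dormant form, taken by itself, has a time constant of 0.198 d, about twice as long as the flask's passage, and at that moment 12.1 % of the catalyst is dormant form beside 30.3 % free catalyst. Against the clock number of 0.280 reckoned for the flask, theta, with less coupling partner, carries 0.415, and it reads 43.8 % after 0.625 d, where eta, with more coupling partner and more catalyst, reads 49.7 %.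

The numbers in the tables were generated by integration for an exercise; scatter was added.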